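## Retrosynthetic overview
1. Target (9) ⇐ hydrogenolysis of two aryl benzyl ethers ⇐ diol 8 ⇐ hydride reduction of the ester and aldehyde of tetralin 7.
2. The only ring (C1–C8a) is closed by an acid-promoted 6-endo Friedel–Crafts hydroarylation of the α-alkylidene aldehyde 6. The C3 stereocentre directs C1 and C2 to the all-trans arrangement.
3. Enal 6 ⇐ crossed aldol condensation (C1–C2 bond) of aldehyde 4 with vanillin benzyl ether (5).
4. Aldehyde 4 ⇐ dual photoredox/iminium decarboxylative β-benzylation (C3–C4 bond) of ethyl 4-oxobut-2-enoate (2) with arylacetic acid 1. This sets C3, the only catalyst-controlled stereocentre.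

Assumptions:
- Compound 1 is commercial. Otherwise it is one step from homovanillic acid (BnBr/K2CO3, then LiOH).
- The (R)-catalyst 3 is taken to give the R-configured C3 by the usual shielding model for diarylprolinol-silyl-ether iminium ions. If the opposite sense is found, the (S)-catalyst is used.

## Route

**Step 1**
Reactants: 1 (4-(benzyloxy)-3-methoxyphenylacetic acid), 2 (ethyl (E)-4-oxobut-2-enoate), 3 ((R)-α,α-diphenylprolinol TMS ether, chiral amine catalyst)
Product: 4, ethyl (R)-2-[4-(benzyloxy)-3-methoxybenzyl]-4-oxobutanoate
Conditions: 3 (20 mol %), 4CzIPN (2 mol %), K2HPO4 (0.5 equiv), MeCN/DMSO 4:1, blue LEDs (455 nm), 10 °C, 24 h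
Reagents that add atoms: none (CO2 is lost; the catalysts are not incorporated)
Why: Proposed new method: amine 3 condenses with the aldehyde of 2 to give a chiral (E)-iminium ion. Excited 4CzIPN oxidises the arylacetate, which loses CO2 to give the nucleophilic 4-benzyloxy-3-methoxybenzyl radical. The radical adds to the iminium β-carbon (the CO2Et-bearing carbon) on the face anti to the CAr2OTMS group, which sets C3 as R. 4CzIPN•⁻ then reduces the α-iminyl radical to the enamine, which is protonated and hydrolysed. The closest known reactions are photoredox decarboxylative Giese additions and iminium-catalysed radical conjugate additions to enals.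

**Step 2**
Reactants: 4, 5 (4-(benzyloxy)-3-methoxybenzaldehyde)
Product: 6, ethyl (R,E)-2-[4-(benzyloxy)-3-methoxybenzyl]-3-formyl-4-[4-(benzyloxy)-3-methoxyphenyl]but-3-enoate
Conditions: 5 (1.5 equiv), pyrrolidine (20 mol %), PhCO2H (20 mol %), toluene, 4 Å MS, 50 °C, 24 h
Reagents that add atoms: none (water is lost)
Why: enamine-catalysed crossed aldol condensation (Claisen–Schmidt type). Only 4 can enolise, and dehydration gives the conjugated (E)-enal. C3 is a tertiary α-ester centre whose C–H is not conjugated to the iminium or enamine, so mild amine/acid catalysis should not epimerise it.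

**Step 3**
Reactants: 6
Product: 7, ethyl (1S,2R,3R)-7-(benzyloxy)-1-[4-(benzyloxy)-3-methoxyphenyl]-2-formyl-6-methoxy-1,2,3,4-tetrahydronaphthalene-3-carboxylate (lignan numbering)
Conditions: TfOH (10 mol %), CH2Cl2/HFIP 9:1 (0.02 M), 0 °C → rt, 2 h; Et3N quench
Reagents that add atoms: none (isomerisation)
Why: Brønsted-acid Friedel–Crafts hydroarylation (6-endo) of the protonated enal. The p-alkoxyaryl-stabilised allyl cation is attacked by the other ring at the position para to OMe, which gives the 6-OMe/7-OBn pattern. The chair-like transition state places the C3 ester and the new C1 aryl group both equatorial, so they are 1,3-cis. The C2 aldehyde epimerises through its enol to the equatorial position, trans to both neighbours.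

**Step 4**
Reactants: 7
Product: 8, [(1S,2R,3R)-7-(benzyloxy)-1-(4-(benzyloxy)-3-methoxyphenyl)-6-methoxy-tetralin-2,3-diyl]dimethanol
Conditions: LiAlH4 (3 equiv), THF, 0 °C, 1 h; Fieser work-up
Reagents that add atoms: none (hydride only adds hydrogen)
Why: LiAlH4 reduces the ester and the aldehyde to primary alcohols. The benzyl and methyl ethers survive, and the stereocentres are untouched because reduction is faster than enolisation.

**Step 5**
Reactants: 8
Product: 9, (+)-isolariciresinol
Conditions: H2 (1 atm), 10% Pd/C, EtOAc/EtOH 1:1, rt, 6 h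
Reagents that add atoms: none (H2 only adds hydrogen)
Why: catalytic hydrogenolysis cleaves the two aryl benzyl ethers. The diarylmethine C–H, the primary alcohols and the arene rings are unaffected.

## Compound list
1 | 4-(benzyloxy)-3-methoxyphenylacetic acid | COc1cc(CC(=O)O)ccc1OCc1ccccc1 | starting material
2 | ethyl (E)-4-oxobut-2-enoate | CCOC(=O)/C=C/C=O | starting material
3 | (R)-α,α-diphenylprolinol trimethylsilyl ether (chiral amine catalyst) | C[Si](C)(C)OC(c1ccccc1)(c1ccccc1)[C@H]1CCCN1 | starting material
4 | ethyl (R)-2-[4-(benzyloxy)-3-methoxybenzyl]-4-oxobutanoate | CCOC(=O)[C@@H](CC=O)Cc1ccc(OCc2ccccc2)c(OC)c1 | intermediate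
5 | 4-(benzyloxy)-3-methoxybenzaldehyde | COc1cc(C=O)ccc1OCc1ccccc1 | starting material
6 | ethyl (R,E)-2-[4-(benzyloxy)-3-methoxybenzyl]-3-formyl-4-[4-(benzyloxy)-3-methoxyphenyl]but-3-enoate | CCOC(=O)[C@H](Cc1ccc(OCc2ccccc2)c(OC)c1)/C(C=O)=C\c1ccc(OCc2ccccc2)c(OC)c1 | intermediate
7 | tetralin ester-aldehyde (1S,2R,3R) | COc1cc([C@H]2c3cc(OCc4ccccc4)c(OC)cc3C[C@@H](C(=O)OCC)[C@@H]2C=O)ccc1OCc1ccccc1 | intermediate
8 | dibenzyl-protected isolariciresinol (1S,2R,3R) | COc1cc([C@H]2c3cc(OCc4ccccc4)c(OC)cc3C[C@@H](CO)[C@@H]2CO)ccc1OCc1ccccc1 | intermediate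
9 | (+)-isolariciresinol | COc1cc([C@H]2c3cc(O)c(OC)cc3C[C@@H](CO)[C@@H]2CO)ccc1O | target

## Totals
Total steps: 5. Longest linear sequence: 5.

## Three steps most likely to fail
1. **Step 1 (the proposed new method).** Risks are direct reduction of the very electron-poor iminium by 4CzIPN•⁻, benzyl-radical dimerisation, and modest ee.
   Fallback (known chemistry): Evans asymmetric alkylation.
   - Alkylate the N-acyl oxazolidinone of mono-tert-butyl succinate with 4-(benzyloxy)-3-methoxybenzyl bromide (NaHMDS, −78 °C), using the auxiliary enantiomer that gives the R centre.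
   - Convert the imide to the ethyl ester (Ti(OEt)4, EtOH, 60 °C, chosen to avoid racemisation).
   - Cleave the tert-butyl ester with TFA, reduce the acid selectively with BH3·THF, and oxidise with DMP to give 4.
2. **Step 3.** Risks are wrong 1,3-diastereoselectivity, debenzylation under TfOH, and cyclisation at the position ortho to OMe.
   Fallback (changes the bond-forming logic):
   - Run the C1–C2 bond formation as an amine-catalysed aldol addition (no dehydration).
   - Reduce the adduct with NaBH4, which lactonises onto the C3 ester.
   - Ionise the resulting benzylic alcohol with BF3·OEt2 for the Friedel–Crafts ring closure.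
   - Open the lactone with LiAlH4 to give 8.
3. **Step 2.** The crossed aldol condensation of a β-branched aldehyde with an electron-rich benzaldehyde may be slow or give self-condensation.
   Fallback: convert 4 to its TMS enol ether (TMSOTf, Et3N) and do a TiCl4 Mukaiyama aldol with 5 at −78 °C. Then dehydrate (MsCl/Et3N, then DBU) to 6.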